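**Retrosynthetic overview**

- Irisoquin B ⇐ acidolysis of the tert-butyl ether of 2-tert-butoxy-3-heptadecyl-5-methoxy-1,4-benzoquinone.
- That quinone ⇐ one-pot [4+2] ring expansion of 3-tert-butoxy-4-heptadecylcyclobutene-1,2-dione with (Z)-2-methoxyvinyllithium: carbonyl addition makes the ring CH–C(=O) bond, 4π ring opening and 6π electrocyclisation make the C(=O)–C(OMe) bond, and oxidation of the hydroquinone gives the quinone.
- Cyclobutenedione ⇐ di-tert-butyl squarate + heptadecylmagnesium bromide (from 1-bromoheptadecane); vinyl bromide ⇐ methyl vinyl ether.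
- Enabling feature: the ring arc C(=O)–C(OH)=C(C17H35)–C(=O) is a masked cyclobutene-1,2-dione whose O-substituted ring alkene turns the carbonyl next to the alkyl-bearing carbon into a vinylogous ester and leaves the other carbonyl open to attack; the remaining arc CH=C(OMe) is a 2-methoxyvinyl anion.
- Ring order: the purchased four-membered squarate ring is expanded to the six-membered quinone ring in the key step; no other ring is formed.

Key step: step 4

Remark on the chemistry: the target is achiral and its side chain is read as unbranched n-heptadecyl; the stereocentres that appear in 4, 5, 8, 11 and 13 are racemic and are erased again on the way, so no stereocontrol is planned.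

**Step 1**
Reactants: 1 1-bromoheptadecane
Product: 2 heptadecylmagnesium bromide
Conditions: Mg turnings, cat. I2, THF, reflux, slow addition of 1
Reagents that add atoms: magnesium, [Mg]
Why: Grignard formation by insertion of magnesium into the primary C–Br bond, with slow addition of 1 to keep Wurtz homocoupling low.

**Step 2**
Reactants: 2 heptadecylmagnesium bromide; 3 di-tert-butyl squarate
Product: 6 3-tert-butoxy-4-heptadecylcyclobut-3-ene-1,2-dione, via bromomagnesium alkoxide 4 (not isolated), via trifluoroacetate ester 5 (not isolated)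
Conditions: 2 (1.1 equiv), THF, −78 °C; TFAA, −78 → 0 °C; aq NaHCO3
Reagents that add atoms: none
Why: 1,2-addition of the Grignard reagent to one squarate carbonyl, O-trifluoroacetylation, ionisation to the alkoxy-stabilised cyclobutenyl cation and loss of the tert-butyl group from the resulting oxocarbenium ion (the squarate-to-cyclobutenedione 1,3-carbonyl transposition) should give 6 with one tert-butoxy group intact.

**Step 3**
Reactants: 7 methyl vinyl ether
Product: 9 (Z)-1-bromo-2-methoxyethene, via 1,2-dibromo-1-methoxyethane 8 (not isolated)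
Conditions: Br2, CH2Cl2, −78 °C; i-Pr2NEt, −78 °C → reflux; fractional distillation
Reagents that add atoms: bromine, BrBr
Why: electrophilic bromination of the enol ether followed by amine-induced loss of HBr through the α-bromo ether (E1-type, via the oxocarbenium ion) is the standard entry to β-bromovinyl ethers and should favour the Z isomer, which is enriched further by distillation.

**Step 4**
Reactants: 6 3-tert-butoxy-4-heptadecylcyclobut-3-ene-1,2-dione; 9 (Z)-1-bromo-2-methoxyethene
Product: 15 2-tert-butoxy-3-heptadecyl-5-methoxy-1,4-benzoquinone, via (Z)-2-methoxyvinyllithium 10 (not isolated), via vinyl carbinol 11 (not isolated), via dienylketene 12 (not isolated), via cyclohexadienone 13 (not isolated), via hydroquinone 14 (not isolated)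
Conditions: 9 (1.3 equiv), n-BuLi, Et2O, −78 °C; 6 in THF, −78 °C; aq NH4Cl, −78 → 0 °C, organic phase dried over K2CO3; toluene, 110 °C; Ag2O, K2CO3, rt
Reagents that add atoms: none
Why: Bromine–lithium exchange should give the configurationally stable (Z)-2-methoxyvinyllithium 10, whose CH carbon adds 1,2 to the more electrophilic carbonyl of 6 (the one flanked by the tert-butoxy-bearing carbon) and so forms the ring CH–C(=O) bond in carbinol 11. On heating, 11 should undergo 4π conrotatory ring opening to dienylketene 12, whose ketene carbon and methoxy-bearing alkene terminus, two carbons of like acceptor polarity, are joined by a thermal 6π disrotatory electrocyclisation to 13; enolisation gives hydroquinone 14 and Ag2O oxidises it to 15. The closest known reaction type is the Moore-type squarate ring expansion: alkenyllithium addition to a cyclobutenedione, thermal electrocyclic cascade to a hydroquinone, then oxidation. The six-membered ring is closed by 6π electrocyclisation after opening of the four-membered ring, a pericyclic closure that cannot divert to the five-membered ring a polar ketene–enol ether closure would favour. The carbinol carbon of 11 and the CH(OMe) carbon of 13 are formed racemic and are erased by ring opening and aromatisation, so no stereocentre needs control. The step needs regioselective addition, secured by the tert-butoxy group that deactivates the other carbonyl as a vinylogous ester, and outward rotation of the hydroxyl in the ring opening, secured by its donor character, which puts the alkenyl group cis to the ketene and prevents lactonisation.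

**Step 5**
Reactants: 15 2-tert-butoxy-3-heptadecyl-5-methoxy-1,4-benzoquinone
Product: 16 irisoquin B
Conditions: TFA, CH2Cl2, 0 °C → rt
Reagents that add atoms: none
Why: acidolysis of the vinylogous tert-butyl ester (E1 loss of the tert-butyl cation as isobutene) should free the hydroxyl next to the side chain, while the methyl vinylogous ester is inert to anhydrous acid.

**Compound list**

1 | 1-bromoheptadecane | CCCCCCCCCCCCCCCCCBr | starting material
2 | heptadecylmagnesium bromide | CCCCCCCCCCCCCCCCC[Mg]Br | intermediate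
3 | di-tert-butyl squarate (3,4-di-tert-butoxycyclobut-3-ene-1,2-dione) | CC(C)(C)OC1=C(OC(C)(C)C)C(=O)C1=O | starting material
4 | bromomagnesium 2,3-di-tert-butoxy-1-heptadecyl-4-oxocyclobut-2-en-1-olate (racemic) | CCCCCCCCCCCCCCCCCC1(O[Mg]Br)C(OC(C)(C)C)=C(OC(C)(C)C)C1=O | intermediate
5 | 2,3-di-tert-butoxy-1-heptadecyl-4-oxocyclobut-2-en-1-yl trifluoroacetate (racemic) | CCCCCCCCCCCCCCCCCC1(OC(=O)C(F)(F)F)C(OC(C)(C)C)=C(OC(C)(C)C)C1=O | intermediate
6 | 3-tert-butoxy-4-heptadecylcyclobut-3-ene-1,2-dione | CCCCCCCCCCCCCCCCCC1=C(OC(C)(C)C)C(=O)C1=O | intermediate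
7 | methyl vinyl ether (methoxyethene) | COC=C | starting material
8 | 1,2-dibromo-1-methoxyethane (racemic) | COC(Br)CBr | intermediate
9 | (Z)-1-bromo-2-methoxyethene | CO/C=C\Br | intermediate
10 | (Z)-2-methoxyvinyllithium | CO/C=C\[Li] | intermediate
11 | 3-tert-butoxy-2-heptadecyl-4-hydroxy-4-[(Z)-2-methoxyvinyl]cyclobut-2-en-1-one (racemic) | CCCCCCCCCCCCCCCCCC1=C(OC(C)(C)C)C(O)(/C=C\OC)C1=O | intermediate
12 | (3Z,5Z)-3-tert-butoxy-2-heptadecyl-4-hydroxy-6-methoxyhexa-1,3,5-trien-1-one | CCCCCCCCCCCCCCCCCC(=C=O)/C(OC(C)(C)C)=C(O)\C=C/OC | intermediate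
13 | 5-tert-butoxy-6-heptadecyl-4-hydroxy-2-methoxycyclohexa-3,5-dien-1-one (racemic) | CCCCCCCCCCCCCCCCCC1=C(OC(C)(C)C)C(O)=CC(OC)C1=O | intermediate
14 | 2-tert-butoxy-3-heptadecyl-5-methoxybenzene-1,4-diol | CCCCCCCCCCCCCCCCCc1c(OC(C)(C)C)c(O)cc(OC)c1O | intermediate
15 | 2-tert-butoxy-3-heptadecyl-5-methoxycyclohexa-2,5-diene-1,4-dione | CCCCCCCCCCCCCCCCCC1=C(OC(C)(C)C)C(=O)C=C(OC)C1=O | intermediate
16 | irisoquin B (3-heptadecyl-2-hydroxy-5-methoxycyclohexa-2,5-diene-1,4-dione) | CCCCCCCCCCCCCCCCCC1=C(O)C(=O)C=C(OC)C1=O | target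

**Totals**

Total step count: 5. Longest linear sequence: 4 steps (steps 1, 2, 4, 5).

**Steps most likely to fail**

1. Step 4 (key step). The β-methoxyvinyl carbinol may lose methanol by acid-triggered allylic transposition during the quench. The vinyllithium may fragment by β-elimination before it adds. The inward methoxy group may slow the ring closure enough for ketene side reactions to take over. The fallback sets out from 1 and comes back at 16 by the classical arene route. 1,2,4,5-Tetramethoxybenzene is lithiated between two methoxy groups (n-BuLi, THF, 0 °C) to 2,3,5,6-tetramethoxyphenyllithium F1. F1 is alkylated with 1 to 3-heptadecyl-1,2,4,5-tetramethoxybenzene F2. Oxidative demethylation with (NH4)2Ce(NO3)6 in MeCN/H2O gives 3-heptadecyl-2,5-dimethoxy-1,4-benzoquinone F3. Saponification of both vinylogous esters (aq NaOH, EtOH, then HCl) gives 3-heptadecyl-2,5-dihydroxy-1,4-benzoquinone F4. Acid-catalysed etherification in MeOH (cat. H2SO4, reflux) should methylate only the hydroxyl not flanked by the side chain and give 16.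

2. Step 3. The dehydrobromination may give poor Z/E control, and the volatile, acid-sensitive bromide may be lost on distillation; E isomer carried forward is destroyed by fragmentation on lithiation. The fallback sets out from 6 and comes back at 16, using purchased (Z)-1-bromo-2-ethoxyethene in place of 9. Bromine–lithium exchange gives (Z)-2-ethoxyvinyllithium F5. Addition to 6 gives 3-tert-butoxy-4-[(Z)-2-ethoxyvinyl]-2-heptadecyl-4-hydroxycyclobut-2-en-1-one F6. Thermolysis in toluene runs through (3Z,5Z)-3-tert-butoxy-6-ethoxy-2-heptadecyl-4-hydroxyhexa-1,3,5-trien-1-one F7 and 5-tert-butoxy-2-ethoxy-6-heptadecyl-4-hydroxycyclohexa-3,5-dien-1-one F8 to 2-tert-butoxy-5-ethoxy-3-heptadecylbenzene-1,4-diol F9. Ag2O oxidation gives 2-tert-butoxy-5-ethoxy-3-heptadecyl-1,4-benzoquinone F10. TFA in CH2Cl2 removes the tert-butyl group to give 5-ethoxy-3-heptadecyl-2-hydroxy-1,4-benzoquinone F11. Acid-catalysed alkoxy exchange of the unhindered vinylogous ester in MeOH (cat. H2SO4) gives 16.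

3. Step 2. The Grignard reagent may add twice, or the second tert-butyl group may be lost under the acidic transposition conditions. The fallback sets out from 2 and comes back at 6, installing the tert-butyl group after the acid step. Addition of 2 to diisopropyl squarate (THF, −78 °C, NH4Cl quench) gives 4-heptadecyl-4-hydroxy-2,3-diisopropoxycyclobut-2-en-1-one F12. Catalytic concentrated HCl in CH2Cl2 rearranges it to 3-heptadecyl-4-isopropoxycyclobut-3-ene-1,2-dione F13. Aqueous HCl in THF hydrolyses the vinylogous ester to 3-heptadecyl-4-hydroxycyclobut-3-ene-1,2-dione F14. O-tert-butylation of this vinylogous acid with tert-butyl 2,2,2-trichloroacetimidate (CH2Cl2/cyclohexane, rt) gives 6.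

**Further compounds**

F1 | step 4 | 2,3,5,6-tetramethoxyphenyllithium | [Li]c1c(OC)c(OC)cc(OC)c1OC
F2 | step 4 | 3-heptadecyl-1,2,4,5-tetramethoxybenzene | CCCCCCCCCCCCCCCCCc1c(OC)c(OC)cc(OC)c1OC
F3 | step 4 | 3-heptadecyl-2,5-dimethoxy-1,4-benzoquinone | CCCCCCCCCCCCCCCCCC1=C(OC)C(=O)C=C(OC)C1=O
F4 | step 4 | 3-heptadecyl-2,5-dihydroxy-1,4-benzoquinone | CCCCCCCCCCCCCCCCCC1=C(O)C(=O)C=C(O)C1=O
F5 | step 3 | (Z)-2-ethoxyvinyllithium | CCO/C=C\[Li]
F6 | step 3 | 3-tert-butoxy-4-[(Z)-2-ethoxyvinyl]-2-heptadecyl-4-hydroxycyclobut-2-en-1-one (racemic) | CCCCCCCCCCCCCCCCCC1=C(OC(C)(C)C)C(O)(/C=C\OCC)C1=O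
F7 | step 3 | (3Z,5Z)-3-tert-butoxy-6-ethoxy-2-heptadecyl-4-hydroxyhexa-1,3,5-trien-1-one | CCCCCCCCCCCCCCCCCC(=C=O)/C(OC(C)(C)C)=C(O)\C=C/OCC
F8 | step 3 | 5-tert-butoxy-2-ethoxy-6-heptadecyl-4-hydroxycyclohexa-3,5-dien-1-one (racemic) | CCCCCCCCCCCCCCCCCC1=C(OC(C)(C)C)C(O)=CC(OCC)C1=O
F9 | step 3 | 2-tert-butoxy-5-ethoxy-3-heptadecylbenzene-1,4-diol | CCCCCCCCCCCCCCCCCc1c(OC(C)(C)C)c(O)cc(OCC)c1O
F10 | step 3 | 2-tert-butoxy-5-ethoxy-3-heptadecyl-1,4-benzoquinone | CCCCCCCCCCCCCCCCCC1=C(OC(C)(C)C)C(=O)C=C(OCC)C1=O
F11 | step 3 | 5-ethoxy-3-heptadecyl-2-hydroxy-1,4-benzoquinone | CCCCCCCCCCCCCCCCCC1=C(O)C(=O)C=C(OCC)C1=O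
F12 | step 2 | 4-heptadecyl-4-hydroxy-2,3-diisopropoxycyclobut-2-en-1-one (racemic) | CCCCCCCCCCCCCCCCCC1(O)C(OC(C)C)=C(OC(C)C)C1=O
F13 | step 2 | 3-heptadecyl-4-isopropoxycyclobut-3-ene-1,2-dione | CCCCCCCCCCCCCCCCCC1=C(OC(C)C)C(=O)C1=O
F14 | step 2 | 3-heptadecyl-4-hydroxycyclobut-3-ene-1,2-dione | CCCCCCCCCCCCCCCCCC1=C(O)C(=O)C1=O
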